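## Analysis of the target

The target (26) has three rings: an isocoumarin, made of benzenoid ring A and lactone ring B (C1 carbonyl, O2, C3 pentyl, C4 H, C6 OH, C8 O), and a benzoic acid, ring C, bonded to C8 through an ether oxygen. Ring C is numbered here from the carboxyl carbon: C1' (CO2H), C2' (OH), C3' (H), C4' (OH), C5' (ether oxygen), C6' (pentyl), so five of its six positions are substituted. There is no stereocentre, and the diaryl ether axis, with only three ortho substituents, is not expected to be configurationally stable, so no stereochemical element has to be controlled. The sensitive groups are the enol lactone of ring B (opened by hydroxide and alkoxide), the 2,4-dihydroxybenzoic acid of ring C (decarboxylates in hot acid) and three free phenols (oxidation). The hard part is the C8–O–C5' bond: C5' sits between the C4' hydroxyl and the C6' pentyl chain, C8 sits next to C8a with its peri carbonyl, and ring C is far too electron-rich for nucleophilic aromatic substitution. An aryl–oxygen coupling would therefore have to join a doubly ortho-substituted, electron-rich partner to a chelated phenol. The strategy rests on ring C being a resorcinol: the C4' oxygen can start as the carbonyl oxygen of a ketene and C5' as the far carbon of the vinyl group on that ketene. The ether oxygen is then bonded to C5' while C5' is still an unhindered vinylic CH, and ring C is grown around it, with C2' and C3' supplied by an alkoxyalkyne.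

## Retrosynthetic reasoning

26 from 25. The last operation only removes alkyl groups: the C6 methyl ether, which comes from starting material 4, and the C2' ethyl ether, which comes from alkyne 17. A boron trihalide cleaves both without touching the diaryl ether or the lactone, so no skeletal bond changes at the end and the decarboxylation-prone dihydroxy acid is exposed only once.

25 from 22 through 24. The C1'–carboxyl bond is cut next. In 22 the position C1' is the only one para to the free C4' hydroxyl, so an electrophilic one-carbon unit (Vilsmeier–Haack formylation) is directed there, and a chlorite oxidation raises the aldehyde 24 to the acid 25. The carboxyl carbon is deliberately not carried through the ring-forming step: an ester on the diazo carbon would turn the ketene into an acylketene, which tends to react with ynol ethers as a heterodiene instead of by [2+2] addition. A halogenation and carbonylation at C1' was considered, but it would mean a carbonylation at an electron-rich bromide flanked by ethoxy and pentyl and an ester cleavage beside the lactone; it is kept as a fallback.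

22 from 16 and 17. This is the central disconnection. Ring C is opened at C4'–C5', C4'–C3' and C1'–C2', and the C1'–C6' bond is traced back to a 1,2-shift. That leaves the diazo ketone 16, in which C5' is already bonded to the C8 oxygen and C6' already carries pentyl, and ethoxyethyne 17, which supplies C3' (H) and C2' (OEt). The gain is that the crowded diaryl ether is never made by joining two arenes, and that four of the five ring C substituents are fixed by connectivity. The forward reaction must generate the vinylketene under neutral conditions and let it add the alkyne in one orientation.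

16 from 14 through 15. The C1'–C4' bond of the diazo ketone is made by acylating a diazoalkane with the acid chloride 15. The α-carbon of 15 is fully substituted, so it cannot form a ketene by dehydrohalogenation, and its double bond is a poor dipolarophile.

14 from 8 and 12 through 13. The C5'–O bond is cut here, at the stage where C5' is the β-carbon of an acrylate. The forward reaction is an addition–elimination of the phenoxide of 8 on the enol tosylate 12, at a CH carbon activated by both the ester and the leaving group. The ester is allyl because it must later be removed without hydroxide, which would open ring B and attack the vinylogous carbonate; palladium-catalysed deallylation of 13 gives 14 under neutral conditions.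

12 from 9 through 11. The C5'–C6' bond is a crossed Claisen bond between the α-carbon of allyl heptanoate 9 and a formate ester; tosylation of the resulting formyl ester 11 turns the enol oxygen into the leaving group.

8 from 4 and 3. Rings A and B are made first and by routine chemistry. Selective cleavage of the chelated C8 methyl ether of 7 frees the phenol 8. The O2–C3 bond of 7 comes from cyclodehydration of keto acid 6. The C4–C3 bond comes from lateral lithiation of the toluic acid 4 and acylation with the Weinreb amide 3, which is made from 1 and 2 and stops cleanly at the ketone.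

## Alternatives that were turned down

Alternative 1: The cut runs through ring A: the C8–O bond and the C8a–C1 bond would be made together. Forward, a fluoride-induced elimination would generate 3-chloro-5-methoxybenzyne A3; the phenoxide of methyl 3-hydroxy-4,6-dimethoxy-2-pentylbenzoate A2 would add at the aryne carbon remote from chlorine, and the aryl anion left next to chlorine would be carboxylated to give 2-chloro-6-[4,6-dimethoxy-3-(methoxycarbonyl)-2-pentylphenoxy]-4-methoxybenzoic acid A1.
- For: addition to an aryne is little affected by ortho substituents on the phenoxide, the inductive effect of chlorine fixes the site of attack, and no metal, diazo compound or light is needed. On convergence and on the number of steps to the ether bond this route is stronger than the chosen one.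
- Against: A2 is itself a pentasubstituted benzene with a free hydroxyl wedged between methoxy and pentyl, and its five groups must be placed by a separate series of aromatic substitutions. The aryl anion must be carboxylated faster than it is protonated, while the carboxylating gas reversibly ties up the phenoxide as a carbonate. After A1, ring B is still missing: it needs a cross-coupling at an electron-rich aryl chloride beside a carboxyl group and a lactonization that must go 6-endo. The ring C methyl ester, shielded by pentyl and methoxy, must finally be cleaved next to a hydroxide-sensitive lactone.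
- Comparison: the chosen strategy gives up convergence at the ether bond, but ring B is finished first and the substitution pattern of ring C follows from connectivity.

Alternative 2: Rings A and B and the ether bond would all be cut at once: C4a–C8a, C5–C6 and C8–O. Forward, heating (3Z)-non-3-en-1-yn-4-yl 5-ethoxypenta-2,4-diynoate A5 would bring about a hexadehydro-Diels–Alder reaction to a C7–C8 aryne, across which A2 would add its O–H to give methyl 3-[(6-ethoxy-1-oxo-3-pentyl-1H-isochromen-8-yl)oxy]-4,6-dimethoxy-2-pentylbenzoate A4.
- For: two rings and the ether in one reagent-free step, and the C6 alkoxy group directs the oxygen nucleophile to C8. In bonds formed per step this is clearly stronger than the chosen route.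
- Against: A5 combines an ynol ether, a diynoate and an enol ester in one small molecule. The tether closes a six-membered ring, which makes this cycloaddition slower than with the usual three-atom tether, so it needs temperatures at which ethyl ynol ethers lose ethylene to give ketenes. The hindered phenol A2 can also react with the aryne through its free ring carbon instead of its oxygen. The route still needs A2 and ends with the same shielded methyl ester.
- Comparison: the chosen strategy forms fewer bonds in its key step, but every intermediate before the diazo ketone is an ordinary stable compound and the alkyne is commercial.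

Alternative 3: Ring C would be cut at C1'–C6' and C2'–C3' and made at the cyclohexane-1,3-dione oxidation level. Forward, a base would add a malonate diester to the β-carbon of methyl 4-methoxy-2-methyl-6-{[(3Z)-2-oxonon-3-en-3-yl]oxy}benzoate A7, and the methyl ketone enolate would then close on a malonate ester (Michael–Claisen) to give methyl 5-[5-methoxy-2-(methoxycarbonyl)-3-methylphenoxy]-2,4-dioxo-6-pentylcyclohexane-1-carboxylate A6 (racemic, all-trans).
- For: cheap reagents, no light, the standard way to make 5-alkylresorcylates, and the C1' carboxyl carbon is present from the start. On that last point it is stronger than the chosen route, which spends two steps on C1'.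
- Against: the α-aryloxy group makes A7 a poorer and more hindered Michael acceptor. A6 must be dehydrogenated across C5'–C6' while the C5'–O bond, α to a carbonyl on a ring that aromatizes just as well by losing the phenol, has to survive. Three stereocentres are made only to be erased. Ring B would have to be built afterwards by lateral metalation in a molecule that then carries a second ester and acidic phenols.
- Comparison: the chosen strategy delivers ring C directly at the aromatic oxidation level with the ether in place, at the price of a photochemical step and a later carboxylation.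

Key step: step 10

Assumption: compounds 12 to 16 are drawn as E isomers, the geometry expected on thermodynamic grounds; it is not carried into 22, because C5' and C6' end as aromatic carbons. Compound 11 is drawn as its aldehyde tautomer; it is racemic, configurationally labile and in equilibrium with its enol.

## Route

Step 1
Reactants: 1 hexanoyl chloride; 2 N,O-dimethylhydroxylamine hydrochloride
Product: 3 N-methoxy-N-methylhexanamide
Conditions: pyridine, CH2Cl2, 0 °C to rt
Reagents that add atoms: none
Why: Acylation of the hydroxylamine by the acid chloride (Weinreb amide formation); no competing functionality.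

Step 2
Reactants: 4 2,4-dimethoxy-6-methylbenzoic acid; 3 N-methoxy-N-methylhexanamide
Product: 6 2,4-dimethoxy-6-(2-oxoheptyl)benzoic acid, via dilithium dianion 5 (not isolated)
Conditions: LiN(iPr)2 (2.4 equiv), THF, −78 to 0 °C; then 3, −78 to 0 °C; aq. HCl
Reagents that add atoms: none
Why: Lateral (benzylic) lithiation of the ortho-toluic acid as its dianion, then acylation by the Weinreb amide. The chelated tetrahedral adduct releases the ketone only on acid work-up, so neither over-addition nor proton transfer from the product can occur.

Step 3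
Reactants: 6 2,4-dimethoxy-6-(2-oxoheptyl)benzoic acid
Product: 7 6,8-dimethoxy-3-pentyl-1H-isochromen-1-one
Conditions: p-TsOH·H2O (cat.), toluene, reflux, Dean–Stark
Reagents that add atoms: none
Why: Acid-catalysed cyclodehydration (enol lactonization) of a 2-(2-oxoalkyl)benzoic acid; the conjugated isocoumarin is the thermodynamic product once water is removed.

Step 4
Reactants: 7 6,8-dimethoxy-3-pentyl-1H-isochromen-1-one
Product: 8 8-hydroxy-6-methoxy-3-pentyl-1H-isochromen-1-one
Conditions: BCl3 (1.5 equiv), CH2Cl2, −78 to 0 °C; then H2O
Reagents that add atoms: none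
Why: Chelation-controlled ether cleavage: BCl3 bound to the lactone carbonyl reaches only the peri C8 methoxy group through a six-membered chelate, and the C6 ether is untouched at this temperature.

Step 5
Reactants: 9 prop-2-en-1-yl heptanoate
Product: 11 prop-2-en-1-yl 2-formylheptanoate (racemic), via lithium enolate 10 (not isolated)
Conditions: LiN(iPr)2 (1.1 equiv), THF, −78 °C; HCO2Et (3 equiv), −78 to −20 °C; aq. HCl
Reagents that add atoms: ethyl formate, CCOC=O
Why: Crossed Claisen condensation of the ester enolate with a non-enolizable formate. The ethoxide released is consumed in deprotonating the product, and the low temperature keeps the allyl ester enolate from Claisen rearrangement.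

Step 6
Reactants: 11 prop-2-en-1-yl 2-formylheptanoate
Product: 12 prop-2-en-1-yl (2E)-3-[(4-methylbenzenesulfonyl)oxy]-2-pentylprop-2-enoate
Conditions: TsCl, N-methylimidazole, Et3N, CH2Cl2, 0 °C
Reagents that add atoms: p-toluenesulfonyl chloride, Cc1ccc(cc1)S(=O)(=O)Cl
Why: O-Sulfonylation of the enol of an α-formyl ester through the N-sulfonylimidazolium salt; non-chelating amine conditions favour the E enol tosylate, and either geometry would serve in step 7.

Step 7
Reactants: 8 8-hydroxy-6-methoxy-3-pentyl-1H-isochromen-1-one; 12 prop-2-en-1-yl (2E)-3-[(4-methylbenzenesulfonyl)oxy]-2-pentylprop-2-enoate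
Product: 13 prop-2-en-1-yl (2E)-3-[(6-methoxy-1-oxo-3-pentyl-1H-isochromen-8-yl)oxy]-2-pentylprop-2-enoate
Conditions: Cs2CO3, DMF, rt to 50 °C
Reagents that add atoms: none
Why: Addition–elimination (nucleophilic vinylic substitution) of the phenoxide at the β-carbon of the vinylogous sulfonate, an unhindered CH activated by ester and leaving group. The E vinyl ether, with aryloxy trans to the ester, is the thermodynamically preferred isomer.

Step 8
Reactants: 13 prop-2-en-1-yl (2E)-3-[(6-methoxy-1-oxo-3-pentyl-1H-isochromen-8-yl)oxy]-2-pentylprop-2-enoate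
Product: 14 (2E)-3-[(6-methoxy-1-oxo-3-pentyl-1H-isochromen-8-yl)oxy]-2-pentylprop-2-enoic acid
Conditions: Pd(PPh3)4 (5 mol %), HCO2H, Et3N, THF, rt
Reagents that add atoms: none
Why: Tsuji–Trost deallylation: zerovalent palladium ionizes the allyl ester and formate reduces the π-allyl complex to propene. The neutral conditions spare the enol lactone and the vinylogous carbonate, both of which hydroxide would attack.

Step 9
Reactants: 14 (2E)-3-[(6-methoxy-1-oxo-3-pentyl-1H-isochromen-8-yl)oxy]-2-pentylprop-2-enoic acid
Product: 16 (3E)-1-diazo-4-[(6-methoxy-1-oxo-3-pentyl-1H-isochromen-8-yl)oxy]-3-pentylbut-3-en-2-one, via acid chloride 15 (not isolated)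
Conditions: (COCl)2, DMF (cat.), CH2Cl2, 0 °C to rt; evaporate; then CH2N2 (3 equiv), Et2O/THF, 0 °C
Reagents that add atoms: diazomethane, C=[N+]=[N-]
Why: Acylation of diazomethane by the acid chloride (first stage of the Arndt–Eistert sequence). The double bond is trisubstituted and carries the aryloxy donor, so it is a poor dipolarophile, and the acid chloride has no α-hydrogen from which a ketene could form.

Step 10
Reactants: 16 (3E)-1-diazo-4-[(6-methoxy-1-oxo-3-pentyl-1H-isochromen-8-yl)oxy]-3-pentylbut-3-en-2-one; 17 ethoxyethyne
Product: 22 8-(4-ethoxy-2-hydroxy-6-pentylphenoxy)-6-methoxy-3-pentyl-1H-isochromen-1-one, via aryloxyvinylketene 18 (not isolated), via 4-alkenylcyclobutenone 19 (not isolated), via dienylketene 20 (not isolated), via cyclohexadienone 21 (not isolated)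
Conditions: 17 (4 equiv, hexane solution), ClCH2CH2Cl (0.05 M), hν (365 nm), rt; then 80 °C, sealed tube
Reagents that add atoms: none
Why: Excitation of the diazo ketone expels N2 and the alkenyl group migrates from the carbonyl carbon to the diazo carbon (Wolff rearrangement, C6' to C1'), giving aryloxyvinylketene 18. The ketene acts as a 2π partner toward the electron-rich alkyne: its carbonyl carbon (C4') bonds to the unsubstituted alkyne carbon (C3') and its α-carbon (C1') to the ethoxy-bearing carbon (C2'), giving cyclobutenone 19. Reversible 4π electrocyclic opening of 19 (C4'–C1' cleaved) gives dienylketene 20, and ring C closes by thermal 6π electrocyclization (six-membered, C4'–C5') to dienone 21, which tautomerizes to phenol 22. The closest known reaction type is the Danheiser benzannulation in its photochemical Wolff variant with alkoxyalkynes. No stereocentre survives: the sp3 carbons of 19 and 21 are racemic and become aromatic. The one selectivity needed is the orientation of the [2+2] step, set by the polarization of the ynol ether (nucleophilic at its CH carbon) against the electrophilic ketene carbon; every other position follows from connectivity. The 365 nm light addresses the long-wavelength band of the diazo ketone, where the isocoumarin absorbs only weakly, and the neutral medium leaves the lactone intact. The E geometry of 16 keeps the aryloxy group on the outside of the closing triene.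

Step 11
Reactants: 22 8-(4-ethoxy-2-hydroxy-6-pentylphenoxy)-6-methoxy-3-pentyl-1H-isochromen-1-one
Product: 24 6-ethoxy-4-hydroxy-3-[(6-methoxy-1-oxo-3-pentyl-1H-isochromen-8-yl)oxy]-2-pentylbenzaldehyde, via iminium chloride 23 (not isolated)
Conditions: POCl3, DMF, 0 °C to rt; then aq. NaOAc
Reagents that add atoms: N,N-dimethylformamide, CN(C)C=O; water, O
Why: Vilsmeier–Haack formylation of the most electron-rich ring at C1', para to the free hydroxyl and ortho to ethoxy. This is the position between alkyl and alkoxy that 5-alkylresorcinol ethers take in preference to the one between the two oxygens; ring A is deactivated by the lactone carbonyl.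

Step 12
Reactants: 24 6-ethoxy-4-hydroxy-3-[(6-methoxy-1-oxo-3-pentyl-1H-isochromen-8-yl)oxy]-2-pentylbenzaldehyde
Product: 25 6-ethoxy-4-hydroxy-3-[(6-methoxy-1-oxo-3-pentyl-1H-isochromen-8-yl)oxy]-2-pentylbenzoic acid
Conditions: NaClO2, NaH2PO4, 2-methylbut-2-ene (30 equiv), t-BuOH/THF/H2O, 0 °C to rt
Reagents that add atoms: sodium chlorite, [Na+].[O-]Cl=O
Why: Pinnick (Lindgren) oxidation of the aldehyde at buffered acidic pH, where the lactone is stable; the large excess of alkene takes up hypochlorous acid before it can chlorinate the phenol ring.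

Step 13
Reactants: 25 6-ethoxy-4-hydroxy-3-[(6-methoxy-1-oxo-3-pentyl-1H-isochromen-8-yl)oxy]-2-pentylbenzoic acid
Product: 26 4,6-dihydroxy-3-[(6-hydroxy-1-oxo-3-pentyl-1H-isochromen-8-yl)oxy]-2-pentylbenzoic acid
Conditions: BBr3 (6 equiv), CH2Cl2, −78 °C to rt; then H2O, 0 °C
Reagents that add atoms: none
Why: Lewis acid cleavage of the alkyl aryl ethers: the C2' ethyl ether is assisted by chelation to the neighbouring carboxyl, and the C6 methyl ether follows at room temperature. Diaryl ether and enol lactone are inert to BBr3, and the cold aqueous quench avoids decarboxylation of the dihydroxy acid.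

## Compound list

1 | hexanoyl chloride | CCCCCC(=O)Cl | starting material
2 | N,O-dimethylhydroxylamine hydrochloride | CNOC.Cl | starting material
3 | N-methoxy-N-methylhexanamide | CCCCCC(=O)N(C)OC | intermediate
4 | 2,4-dimethoxy-6-methylbenzoic acid | COc1cc(C)c(C(=O)O)c(OC)c1 | starting material
5 | lithium 2-(lithiomethyl)-4,6-dimethoxybenzoate (dianion of 4) | [Li]Cc1cc(OC)cc(OC)c1C(=O)O[Li] | intermediate (not isolated)
6 | 2,4-dimethoxy-6-(2-oxoheptyl)benzoic acid | CCCCCC(=O)Cc1cc(OC)cc(OC)c1C(=O)O | intermediate
7 | 6,8-dimethoxy-3-pentyl-1H-isochromen-1-one | CCCCCc1cc2cc(OC)cc(OC)c2c(=O)o1 | intermediate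
8 | 8-hydroxy-6-methoxy-3-pentyl-1H-isochromen-1-one | CCCCCc1cc2cc(OC)cc(O)c2c(=O)o1 | intermediate
9 | prop-2-en-1-yl heptanoate (allyl heptanoate) | CCCCCCC(=O)OCC=C | starting material
10 | lithium enolate of 9 (lithium 1-(prop-2-en-1-yloxy)hept-1-en-1-olate, geometry not relevant) | CCCCCC=C(O[Li])OCC=C | intermediate (not isolated)
11 | prop-2-en-1-yl 2-formylheptanoate (racemic, enolizable) | CCCCCC(C=O)C(=O)OCC=C | intermediate
12 | prop-2-en-1-yl (2E)-3-[(4-methylbenzenesulfonyl)oxy]-2-pentylprop-2-enoate | CCCCC/C(C(=O)OCC=C)=C\OS(=O)(=O)c1ccc(C)cc1 | intermediate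
13 | prop-2-en-1-yl (2E)-3-[(6-methoxy-1-oxo-3-pentyl-1H-isochromen-8-yl)oxy]-2-pentylprop-2-enoate | CCCCC/C(C(=O)OCC=C)=C\Oc1cc(OC)cc2cc(CCCCC)oc(=O)c12 | intermediate
14 | (2E)-3-[(6-methoxy-1-oxo-3-pentyl-1H-isochromen-8-yl)oxy]-2-pentylprop-2-enoic acid | CCCCC/C(C(=O)O)=C\Oc1cc(OC)cc2cc(CCCCC)oc(=O)c12 | intermediate
15 | (2E)-3-[(6-methoxy-1-oxo-3-pentyl-1H-isochromen-8-yl)oxy]-2-pentylprop-2-enoyl chloride | CCCCC/C(C(=O)Cl)=C\Oc1cc(OC)cc2cc(CCCCC)oc(=O)c12 | intermediate (not isolated)
16 | (3E)-1-diazo-4-[(6-methoxy-1-oxo-3-pentyl-1H-isochromen-8-yl)oxy]-3-pentylbut-3-en-2-one | [N-]=[N+]=CC(=O)/C(CCCCC)=C/Oc1cc(OC)cc2cc(CCCCC)oc(=O)c12 | intermediate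
17 | ethoxyethyne | CCOC#C | starting material
18 | (3E)-4-[(6-methoxy-1-oxo-3-pentyl-1H-isochromen-8-yl)oxy]-3-pentylbuta-1,3-dien-1-one | O=C=C/C(CCCCC)=C/Oc1cc(OC)cc2cc(CCCCC)oc(=O)c12 | intermediate (not isolated)
19 | 3-ethoxy-4-{(1E)-1-[(6-methoxy-1-oxo-3-pentyl-1H-isochromen-8-yl)oxy]hept-1-en-2-yl}cyclobut-2-en-1-one (racemic) | CCOC1=CC(=O)C1/C(CCCCC)=C/Oc1cc(OC)cc2cc(CCCCC)oc(=O)c12 | intermediate (not isolated)
20 | (3E,5E)-3-ethoxy-6-[(6-methoxy-1-oxo-3-pentyl-1H-isochromen-8-yl)oxy]-5-pentylhexa-1,3,5-trien-1-one | O=C=C/C(OCC)=C\C(CCCCC)=C\Oc1cc(OC)cc2cc(CCCCC)oc(=O)c12 | intermediate (not isolated)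
21 | 3-ethoxy-6-[(6-methoxy-1-oxo-3-pentyl-1H-isochromen-8-yl)oxy]-5-pentylcyclohexa-2,4-dien-1-one (racemic) | O=C1C=C(OCC)C=C(CCCCC)C1Oc1cc(OC)cc2cc(CCCCC)oc(=O)c12 | intermediate (not isolated)
22 | 8-(4-ethoxy-2-hydroxy-6-pentylphenoxy)-6-methoxy-3-pentyl-1H-isochromen-1-one | CCOc1cc(O)c(Oc2cc(OC)cc3cc(CCCCC)oc(=O)c23)c(CCCCC)c1 | intermediate
23 | N-({6-ethoxy-4-hydroxy-3-[(6-methoxy-1-oxo-3-pentyl-1H-isochromen-8-yl)oxy]-2-pentylphenyl}methylidene)-N-methylmethanaminium chloride | C[N+](C)=Cc1c(OCC)cc(O)c(Oc2cc(OC)cc3cc(CCCCC)oc(=O)c23)c1CCCCC.[Cl-] | intermediate (not isolated)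
24 | 6-ethoxy-4-hydroxy-3-[(6-methoxy-1-oxo-3-pentyl-1H-isochromen-8-yl)oxy]-2-pentylbenzaldehyde | CCOc1cc(O)c(Oc2cc(OC)cc3cc(CCCCC)oc(=O)c23)c(CCCCC)c1C=O | intermediate
25 | 6-ethoxy-4-hydroxy-3-[(6-methoxy-1-oxo-3-pentyl-1H-isochromen-8-yl)oxy]-2-pentylbenzoic acid | CCOc1cc(O)c(Oc2cc(OC)cc3cc(CCCCC)oc(=O)c23)c(CCCCC)c1C(=O)O | intermediate
26 | 4,6-dihydroxy-3-[(6-hydroxy-1-oxo-3-pentyl-1H-isochromen-8-yl)oxy]-2-pentylbenzoic acid | CCCCCc1cc2cc(O)cc(Oc3c(O)cc(O)c(C(=O)O)c3CCCCC)c2c(=O)o1 | target

## Step count and risks

Total: 13 steps. Longest linear sequence: 11 steps (steps 1, 2, 3, 4, 7, 8, 9, 10, 11, 12, 13); steps 5 and 6 form a two-step side branch that joins at step 7.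

Least certain steps:

Step 10 (key step). The aryloxy donor at the terminus makes the vinylketene electron-rich and less electrophilic at its carbonyl carbon. Capture by the ynol ether may therefore lose out to acylation of the product phenol by the ketene, to ketene oligomerization, or to light absorption and photoreaction of the isocoumarin.
Fallback, from 8, returning at 26: ring C is brought in ready-made and the ether is forced by copper catalysis. Commercial 1,3-dimethoxy-5-pentylbenzene F1 is iodinated with N-iodosuccinimide in MeCN between pentyl and methoxy to give 2-iodo-1,5-dimethoxy-3-pentylbenzene F2. Ullmann coupling of F2 with 8 (CuI, picolinic acid, K3PO4, DMSO, 90 °C) gives 8-(2,4-dimethoxy-6-pentylphenoxy)-6-methoxy-3-pentyl-1H-isochromen-1-one F3. Vilsmeier–Haack formylation at C1' gives 4,6-dimethoxy-3-[(6-methoxy-1-oxo-3-pentyl-1H-isochromen-8-yl)oxy]-2-pentylbenzaldehyde F4, and chlorite oxidation gives 4,6-dimethoxy-3-[(6-methoxy-1-oxo-3-pentyl-1H-isochromen-8-yl)oxy]-2-pentylbenzoic acid F5. BBr3 then cleaves the three methyl ethers to give 26. This coupling joins a doubly ortho-substituted iodide to a chelated phenol, which is why it is held in reserve.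

Step 7. The C8 phenoxide is stabilized by the peri carbonyl and may add slowly to the β-carbon; it may instead attack sulfur and take over the sulfonyl group, which returns the formyl ester.
Fallback, from 11 and 8, returning at 13: 11 is converted with (COCl)2 and DMF in CH2Cl2 into prop-2-en-1-yl (2E)-3-chloro-2-pentylprop-2-enoate F6 (an E/Z mixture would serve). This vinylogous acid chloride has no second electrophilic site, and Cs2CO3 in MeCN then effects the addition–elimination with 8 to give 13.

Step 9. Diazomethane may add as a 1,3-dipole across the conjugated double bond, or residual acid may convert the diazo ketone into the chloromethyl ketone with loss of nitrogen.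
Fallback, from 15, returning at 16: the diazo group is introduced by transfer instead of by acylation. Negishi acylation of 15 with MeZnCl and Pd(PPh3)4 in THF gives (3E)-3-{[(6-methoxy-1-oxo-3-pentyl-1H-isochromen-8-yl)oxy]methylidene}octan-2-one F7. LiN(SiMe3)2 at −78 °C followed by 2,2,2-trifluoroethyl trifluoroacetate gives (5E)-1,1,1-trifluoro-5-{[(6-methoxy-1-oxo-3-pentyl-1H-isochromen-8-yl)oxy]methylidene}decane-2,4-dione F8. Methanesulfonyl azide, Et3N and water in MeCN then transfer the diazo group with loss of the trifluoroacetyl group (detrifluoroacetylative diazo transfer) to give 16.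

Step 11. The electrophile may attack C3', between the two oxygens, or the phenol oxygen, because C1' is flanked by ethoxy and pentyl.
Fallback, from 22, returning at 26: C1' is marked by halogenation, which is reliably para to a free phenol. N-Bromosuccinimide in MeCN at −20 °C gives 8-(3-bromo-4-ethoxy-6-hydroxy-2-pentylphenoxy)-6-methoxy-3-pentyl-1H-isochromen-1-one F9. Palladium-catalysed carbonylation (Pd(OAc)2, Xantphos, CO, benzyl alcohol, Et3N, toluene, 100 °C) gives benzyl 6-ethoxy-4-hydroxy-3-[(6-methoxy-1-oxo-3-pentyl-1H-isochromen-8-yl)oxy]-2-pentylbenzoate F10. BBr3 cleaves the benzyl ester and both alkyl ethers to give 26.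

Step 12. Hypochlorous acid or chlorine dioxide formed from chlorite may chlorinate C3' or oxidize the free phenol faster than the scavenger removes them.
Fallback, from 24, returning at 26: the phenol is masked before the oxidation. Benzyl bromide and K2CO3 in DMF give 4-(benzyloxy)-6-ethoxy-3-[(6-methoxy-1-oxo-3-pentyl-1H-isochromen-8-yl)oxy]-2-pentylbenzaldehyde F11. Chlorite oxidation of this fully O-alkylated aldehyde gives 4-(benzyloxy)-6-ethoxy-3-[(6-methoxy-1-oxo-3-pentyl-1H-isochromen-8-yl)oxy]-2-pentylbenzoic acid F12. BBr3 removes benzyl, ethyl and methyl together to give 26.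

## Further compounds

F1 | step 10 | 1,3-dimethoxy-5-pentylbenzene | CCCCCc1cc(OC)cc(OC)c1
F2 | step 10 | 2-iodo-1,5-dimethoxy-3-pentylbenzene | CCCCCc1cc(OC)cc(OC)c1I
F3 | step 10 | 8-(2,4-dimethoxy-6-pentylphenoxy)-6-methoxy-3-pentyl-1H-isochromen-1-one | CCCCCc1cc(OC)cc(OC)c1Oc1cc(OC)cc2cc(CCCCC)oc(=O)c12
F4 | step 10 | 4,6-dimethoxy-3-[(6-methoxy-1-oxo-3-pentyl-1H-isochromen-8-yl)oxy]-2-pentylbenzaldehyde | COc1cc(OC)c(Oc2cc(OC)cc3cc(CCCCC)oc(=O)c23)c(CCCCC)c1C=O
F5 | step 10 | 4,6-dimethoxy-3-[(6-methoxy-1-oxo-3-pentyl-1H-isochromen-8-yl)oxy]-2-pentylbenzoic acid | COc1cc(OC)c(Oc2cc(OC)cc3cc(CCCCC)oc(=O)c23)c(CCCCC)c1C(=O)O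
F6 | step 7 | prop-2-en-1-yl (2E)-3-chloro-2-pentylprop-2-enoate | CCCCC/C(C(=O)OCC=C)=C\Cl
F7 | step 9 | (3E)-3-{[(6-methoxy-1-oxo-3-pentyl-1H-isochromen-8-yl)oxy]methylidene}octan-2-one | CC(=O)/C(CCCCC)=C/Oc1cc(OC)cc2cc(CCCCC)oc(=O)c12
F8 | step 9 | (5E)-1,1,1-trifluoro-5-{[(6-methoxy-1-oxo-3-pentyl-1H-isochromen-8-yl)oxy]methylidene}decane-2,4-dione | FC(F)(F)C(=O)CC(=O)/C(CCCCC)=C/Oc1cc(OC)cc2cc(CCCCC)oc(=O)c12
F9 | step 11 | 8-(3-bromo-4-ethoxy-6-hydroxy-2-pentylphenoxy)-6-methoxy-3-pentyl-1H-isochromen-1-one | CCOc1cc(O)c(Oc2cc(OC)cc3cc(CCCCC)oc(=O)c23)c(CCCCC)c1Br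
F10 | step 11 | benzyl 6-ethoxy-4-hydroxy-3-[(6-methoxy-1-oxo-3-pentyl-1H-isochromen-8-yl)oxy]-2-pentylbenzoate | CCOc1cc(O)c(Oc2cc(OC)cc3cc(CCCCC)oc(=O)c23)c(CCCCC)c1C(=O)OCc1ccccc1
F11 | step 12 | 4-(benzyloxy)-6-ethoxy-3-[(6-methoxy-1-oxo-3-pentyl-1H-isochromen-8-yl)oxy]-2-pentylbenzaldehyde | CCOc1cc(OCc2ccccc2)c(Oc2cc(OC)cc3cc(CCCCC)oc(=O)c23)c(CCCCC)c1C=O
F12 | step 12 | 4-(benzyloxy)-6-ethoxy-3-[(6-methoxy-1-oxo-3-pentyl-1H-isochromen-8-yl)oxy]-2-pentylbenzoic acid | CCOc1cc(OCc2ccccc2)c(Oc2cc(OC)cc3cc(CCCCC)oc(=O)c23)c(CCCCC)c1C(=O)O
A1 | alternative 1 | 2-chloro-6-[4,6-dimethoxy-3-(methoxycarbonyl)-2-pentylphenoxy]-4-methoxybenzoic acid | COc1cc(Cl)c(C(=O)O)c(Oc2c(OC)cc(OC)c(C(=O)OC)c2CCCCC)c1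
A2 | alternative 1 | methyl 3-hydroxy-4,6-dimethoxy-2-pentylbenzoate | CCCCCc1c(O)c(OC)cc(OC)c1C(=O)OC
A3 | alternative 1 | 3-chloro-5-methoxybenzyne (3-chloro-5-methoxy-1,2-didehydrobenzene) | ClC1=CC(OC)=CC#C1
A4 | alternative 2 | methyl 3-[(6-ethoxy-1-oxo-3-pentyl-1H-isochromen-8-yl)oxy]-4,6-dimethoxy-2-pentylbenzoate | CCCCCc1cc2cc(OCC)cc(Oc3c(OC)cc(OC)c(C(=O)OC)c3CCCCC)c2c(=O)o1
A5 | alternative 2 | (3Z)-non-3-en-1-yn-4-yl 5-ethoxypenta-2,4-diynoate | CCOC#CC#CC(=O)O/C(CCCCC)=C\C#C
A6 | alternative 3 | methyl 5-[5-methoxy-2-(methoxycarbonyl)-3-methylphenoxy]-2,4-dioxo-6-pentylcyclohexane-1-carboxylate (racemic, all-trans, one enantiomer drawn) | CCCCC[C@@H]1[C@@H](Oc2cc(OC)cc(C)c2C(=O)OC)C(=O)CC(=O)[C@H]1C(=O)OC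
A7 | alternative 3 | methyl 4-methoxy-2-methyl-6-{[(3Z)-2-oxonon-3-en-3-yl]oxy}benzoate | CCCCC/C=C(\Oc1cc(OC)cc(C)c1C(=O)OC)C(C)=O
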